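The route rests on the C4–C5 bond of the nine-carbon chain between ring A (the 2,6-dihydroxyphenyl ketone) and ring B, counted from the ring-A carbonyl C1. The key step exploits this ketone: C1 activates a cyclopropane that stores C2–C4, and a nickel-catalysed reductive ring-opening cross-electrophile coupling joins cyclopropane carbon C4 to the primary bromide carbon C5 of the complete ring B–C–D fragment, forming the bond and unveiling the linear keto chain in one operation. The precursors are cyclopropyl 2,6-dimethoxyphenyl ketone and a hexamethoxy biaryl bromide. The same ketone, brominated and borylated, also builds ring C; a Suzuki coupling sets the biaryl, and BBr3 frees eight phenols.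

Key step: step 8

Remark on the chemistry: the target has no stereocentre, and its biaryl axis carries only two ortho substituents and rotates freely, so the compound is achiral and no stereocontrol is needed. Ring letters: A = 2,6-dihydroxyphenyl ketone ring; B = catechol ring carrying the chain and the biaryl bond; C = 2,4-dihydroxy-3-acylphenyl ring; D = terminal catechol ring.

Step 1
Reactants: 1 4-bromo-1,2-dimethoxybenzene; 2 1,5-dibromopentane
Product: 4 4-(5-bromopentyl)-1,2-dimethoxybenzene, via arylmagnesium bromide 3 (not isolated)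
Conditions: Mg, THF, reflux; then 2 (3 equiv), Li2CuCl4 (3 mol%), THF, 0 °C → rt
Reagents that add atoms: none
Why: Kochi-type copper-catalysed Grignard cross-coupling with a primary alkyl bromide, where the threefold excess of 2 should keep the reaction at mono-substitution.

Step 2
Reactants: 5 1,3-dimethoxybenzene; 6 N-methoxy-N-methylcyclopropanecarboxamide
Product: 9 cyclopropyl(2,6-dimethoxyphenyl)methanone, via aryllithium 7 (not isolated), via lithium hemiaminal alkoxide 8 (not isolated)
Conditions: n-BuLi, THF, 0 °C → rt; then 6, −78 °C → rt; aq. NH4Cl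
Reagents that add atoms: none
Why: Directed ortho-metalation at C2 between the two methoxy groups followed by a Weinreb ketone synthesis, in which the chelated adduct 8 blocks over-addition and the cyclopropane is not touched.

Step 3
Reactants: 9 cyclopropyl(2,6-dimethoxyphenyl)methanone
Product: 10 (3-bromo-2,6-dimethoxyphenyl)(cyclopropyl)methanone
Conditions: NBS (1.0 equiv), MeCN, 0 °C → rt
Reagents that add atoms: N-bromosuccinimide, O=C1CCC(=O)N1Br
Why: Electrophilic aromatic bromination (SEAr) goes to C3, the only type of position that is ortho to one methoxy group and para to the other, and the first bromine plus the acyl group should slow a second substitution.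

Step 4
Reactants: 10 (3-bromo-2,6-dimethoxyphenyl)(cyclopropyl)methanone
Product: 11 cyclopropyl[2,6-dimethoxy-3-(4,4,5,5-tetramethyl-1,3,2-dioxaborolan-2-yl)phenyl]methanone
Conditions: B2pin2, Pd(dppf)Cl2 (5 mol%), KOAc, 1,4-dioxane, 90 °C
Reagents that add atoms: bis(pinacolato)diboron, CC1(C)OB(OC1(C)C)B1OC(C)(C)C(C)(C)O1
Why: Miyaura borylation of the aryl bromide, in which the weak base KOAc avoids Suzuki homocoupling and the ketone and cyclopropane are inert to Pd(0)/dppf.

Step 5
Reactants: 11 cyclopropyl[2,6-dimethoxy-3-(4,4,5,5-tetramethyl-1,3,2-dioxaborolan-2-yl)phenyl]methanone; 4 4-(5-bromopentyl)-1,2-dimethoxybenzene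
Product: 13 9-(3,4-dimethoxyphenyl)-1-[2,6-dimethoxy-3-(4,4,5,5-tetramethyl-1,3,2-dioxaborolan-2-yl)phenyl]nonan-1-one, via bromozinc enolate 12 (not isolated)
Conditions: 4 (1.5 equiv), NiBr2·dme (10 mol%), 2,2'-bipyridine (10 mol%), Zn dust (3 equiv), NaI (25 mol%), DMA, 40 °C; then aq. NH4Cl
Reagents that add atoms: none
Why: Nickel-catalysed reductive ring-opening cross-electrophile coupling of an aryl cyclopropyl ketone with a primary alkyl bromide (γ-alkylation): Ni(0) inserts into the carbonyl-activated cyclopropane bond, the γ-nickel enolate captures the alkyl radical from 4, and the pinacol boronate should stay intact because no base is present to start transmetalation.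

Step 6
Reactants: 4 4-(5-bromopentyl)-1,2-dimethoxybenzene
Product: 14 1-bromo-2-(5-bromopentyl)-4,5-dimethoxybenzene
Conditions: NBS (1.05 equiv), MeCN, 0 °C → rt
Reagents that add atoms: N-bromosuccinimide, O=C1CCC(=O)N1Br
Why: Electrophilic aromatic bromination (SEAr) of the 4-alkylveratrole goes para to one methoxy group and ortho to the alkyl chain, the usual site for this substitution pattern, and leaves the alkyl bromide alone.

Step 7
Reactants: 13 9-(3,4-dimethoxyphenyl)-1-[2,6-dimethoxy-3-(4,4,5,5-tetramethyl-1,3,2-dioxaborolan-2-yl)phenyl]nonan-1-one; 14 1-bromo-2-(5-bromopentyl)-4,5-dimethoxybenzene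
Product: 15 1-{3-[2-(5-bromopentyl)-4,5-dimethoxyphenyl]-2,6-dimethoxyphenyl}-9-(3,4-dimethoxyphenyl)nonan-1-one
Conditions: Pd(dppf)Cl2 (5 mol%), K3PO4, 1,4-dioxane/H2O, 80 °C
Reagents that add atoms: none
Why: Suzuki–Miyaura coupling, in which Pd(0)/dppf should add to the aryl C–Br bond far faster than to the unactivated primary alkyl C–Br bond, so that the bromopentyl handle is kept for step 8.

Step 8
Reactants: 15 1-{3-[2-(5-bromopentyl)-4,5-dimethoxyphenyl]-2,6-dimethoxyphenyl}-9-(3,4-dimethoxyphenyl)nonan-1-one; 9 cyclopropyl(2,6-dimethoxyphenyl)methanone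
Product: 17 octa-O-methylgiganteone A (the target with all eight phenols as methyl ethers), via bromozinc enolate 16 (not isolated)
Conditions: 9 (2.5 equiv), NiBr2·dme (10 mol%), 2,2'-bipyridine (10 mol%), Zn dust (3 equiv), NaI (25 mol%), DMA, 40 °C; then aq. NH4Cl
Reagents that add atoms: none
Why: Nickel-catalysed reductive ring-opening cross-electrophile coupling of an aryl cyclopropyl ketone with an unactivated primary alkyl bromide (γ-alkylation through a γ-metalated ketone), the reaction type already rehearsed in step 5. Zinc-generated Ni(0)/bipyridine adds oxidatively into the carbonyl-activated C2–C4 bond of the cyclopropane of 9 to give a six-membered oxa-nickelacycle, i.e. a γ-nickel enolate, which captures the primary radical released by halogen abstraction from C5 of 15; reductive elimination forms the C4–C5 bond and leaves enolate 16, which is protonated on work-up. No ring is closed (one three-membered ring is opened, its strain being the driving force) and no stereocentre is formed. The step needs site selectivity in the ring cleavage and chemoselectivity for cross- over homo-coupling: the two carbonyl-flanking cyclopropane bonds of 9 are equivalent and the distal bond is not activated, so only the linear chain can result, and an excess of the cheap ketone 9 over the valuable bromide 15 should suppress dimerisation of the bromide. The ring-C ketone of 15 has no strained ring and is shielded by two ortho substituents, and 15 carries no aryl halide, so nothing else in the molecule should engage nickel.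

Step 9
Reactants: 17 octa-O-methylgiganteone A
Product: 18 giganteone A
Conditions: BBr3 (20 equiv), CH2Cl2, −78 °C → rt; then H2O, 0 °C
Reagents that add atoms: none
Why: Lewis-acid ether cleavage with BBr3 (O–B adduct, then SN2 attack of bromide on methyl) removes all eight methyl groups, the two pairs next to a carbonyl fastest through chelation, while ketones and alkyl chains are inert.

Compound list
1 | 4-bromo-1,2-dimethoxybenzene | COc1ccc(Br)cc1OC | starting material
2 | 1,5-dibromopentane | BrCCCCCBr | starting material
3 | (3,4-dimethoxyphenyl)magnesium bromide | COc1ccc([Mg]Br)cc1OC | intermediate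
4 | 4-(5-bromopentyl)-1,2-dimethoxybenzene | COc1ccc(CCCCCBr)cc1OC | intermediate
5 | 1,3-dimethoxybenzene | COc1cccc(OC)c1 | starting material
6 | N-methoxy-N-methylcyclopropanecarboxamide | CON(C)C(=O)C1CC1 | starting material
7 | (2,6-dimethoxyphenyl)lithium | [Li]c1c(OC)cccc1OC | intermediate
8 | lithium cyclopropyl(2,6-dimethoxyphenyl)[methoxy(methyl)amino]methanolate | COc1cccc(OC)c1C(O[Li])(N(C)OC)C1CC1 | intermediate
9 | cyclopropyl(2,6-dimethoxyphenyl)methanone | COc1cccc(OC)c1C(=O)C1CC1 | intermediate
10 | (3-bromo-2,6-dimethoxyphenyl)(cyclopropyl)methanone | COc1ccc(Br)c(OC)c1C(=O)C1CC1 | intermediate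
11 | cyclopropyl[2,6-dimethoxy-3-(4,4,5,5-tetramethyl-1,3,2-dioxaborolan-2-yl)phenyl]methanone | COc1ccc(B2OC(C)(C)C(C)(C)O2)c(OC)c1C(=O)C1CC1 | intermediate
12 | bromozinc enolate of 13 (double-bond geometry not defined) | COc1ccc(B2OC(C)(C)C(C)(C)O2)c(OC)c1C(O[Zn]Br)=CCCCCCCCc1ccc(OC)c(OC)c1 | intermediate
13 | 9-(3,4-dimethoxyphenyl)-1-[2,6-dimethoxy-3-(4,4,5,5-tetramethyl-1,3,2-dioxaborolan-2-yl)phenyl]nonan-1-one | COc1ccc(B2OC(C)(C)C(C)(C)O2)c(OC)c1C(=O)CCCCCCCCc1ccc(OC)c(OC)c1 | intermediate
14 | 1-bromo-2-(5-bromopentyl)-4,5-dimethoxybenzene | COc1cc(Br)c(CCCCCBr)cc1OC | intermediate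
15 | 1-{3-[2-(5-bromopentyl)-4,5-dimethoxyphenyl]-2,6-dimethoxyphenyl}-9-(3,4-dimethoxyphenyl)nonan-1-one | COc1ccc(-c2cc(OC)c(OC)cc2CCCCCBr)c(OC)c1C(=O)CCCCCCCCc1ccc(OC)c(OC)c1 | intermediate
16 | bromozinc enolate of 17 (double-bond geometry not defined) | COc1cccc(OC)c1C(O[Zn]Br)=CCCCCCCCc1cc(OC)c(OC)cc1-c1ccc(OC)c(C(=O)CCCCCCCCc2ccc(OC)c(OC)c2)c1OC | intermediate
17 | octa-O-methylgiganteone A | COc1cccc(OC)c1C(=O)CCCCCCCCc1cc(OC)c(OC)cc1-c1ccc(OC)c(C(=O)CCCCCCCCc2ccc(OC)c(OC)c2)c1OC | intermediate
18 | giganteone A | O=C(CCCCCCCCc1cc(O)c(O)cc1-c1ccc(O)c(C(=O)CCCCCCCCc2ccc(O)c(O)c2)c1O)c1c(O)cccc1O | target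

Total step count: 9 steps.
Longest linear sequence: 7 steps (steps 2, 3, 4, 5, 7, 8 and 9, from 5 to 18).

Steps most likely to fail

Step 8. Nickel may insert only slowly into the cyclopropane, because the two ortho-methoxy groups twist the carbonyl out of the plane of ring A; reduction or homocoupling of the alkyl bromide could then overtake the cross-coupling. The fallback sets out from 9 and 15 and comes back at 17, and makes the same C4–C5 bond by an alkyl–alkyl Negishi coupling. Compound 9 would be opened with HBr in acetic acid (0 °C → rt) to 4-bromo-1-(2,6-dimethoxyphenyl)butan-1-one F1. Compound 15 would be converted with zinc dust and LiCl (THF, 50 °C) into the alkylzinc bromide of 15 F2. F2 and F1 would then be coupled with Pd-PEPPSI-IPr and LiBr in THF/NMP at rt to give 17.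

Step 5. The carbon–boron bond may be lost under the reducing nickel conditions (protodeboronation or transfer of the aryl group to nickel), or the ring opening may be slow for the reason given for step 8. The fallback sets out from 4 and comes back at 13, and brings the chain in by acylation instead of ring opening. Compound 4 with Mg in THF would give [5-(3,4-dimethoxyphenyl)pentyl]magnesium bromide F3. Copper-catalysed coupling with ethyl 4-bromobutanoate (Li2CuCl4 cat., THF/NMP, 0 °C) would give ethyl 9-(3,4-dimethoxyphenyl)nonanoate F4. MeNHOMe·HCl and i-PrMgCl (THF, −20 °C) would turn it into 9-(3,4-dimethoxyphenyl)-N-methoxy-N-methylnonanamide F5. Commercial 1-bromo-2,4-dimethoxybenzene would be deprotonated between its methoxy groups with LDA (THF, −78 °C) to (3-bromo-2,6-dimethoxyphenyl)lithium F6. Addition of F6 to F5 would give the lithium hemiaminal alkoxide F7 and, after aqueous work-up, 1-(3-bromo-2,6-dimethoxyphenyl)-9-(3,4-dimethoxyphenyl)nonan-1-one F8. Miyaura borylation under the conditions of step 4 would give 13.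

Step 1. The copper-catalysed coupling may not stop cleanly at mono-substitution of the dibromide, and halogen–magnesium exchange may divert the Grignard reagent into homocoupling. The fallback sets out from 1 through its Grignard reagent 3 and comes back at 4, and replaces the direct alkylation by acylation and deoxygenation. Compound 3 would be acylated with 5-bromopentanoyl chloride (Fe(acac)3 cat., THF, −78 °C) to 5-bromo-1-(3,4-dimethoxyphenyl)pentan-1-one F9. Ionic hydrogenation of the electron-rich aryl ketone (Et3SiH, TFA, rt) would give 4.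

Further compounds
F1 | step 8 | 4-bromo-1-(2,6-dimethoxyphenyl)butan-1-one | COc1cccc(OC)c1C(=O)CCCBr
F2 | step 8 | alkylzinc bromide of 15 (C–Br replaced by C–ZnBr) | Br[Zn]CCCCCc1cc(OC)c(OC)cc1-c1ccc(OC)c(C(=O)CCCCCCCCc2ccc(OC)c(OC)c2)c1OC
F3 | step 5 | [5-(3,4-dimethoxyphenyl)pentyl]magnesium bromide | COc1ccc(CCCCC[Mg]Br)cc1OC
F4 | step 5 | ethyl 9-(3,4-dimethoxyphenyl)nonanoate | CCOC(=O)CCCCCCCCc1ccc(OC)c(OC)c1
F5 | step 5 | 9-(3,4-dimethoxyphenyl)-N-methoxy-N-methylnonanamide | CON(C)C(=O)CCCCCCCCc1ccc(OC)c(OC)c1
F6 | step 5 | (3-bromo-2,6-dimethoxyphenyl)lithium | [Li]c1c(OC)ccc(Br)c1OC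
F7 | step 5 | lithium hemiaminal alkoxide from F5 and F6 (racemic) | COc1ccc(Br)c(OC)c1C(O[Li])(N(C)OC)CCCCCCCCc1ccc(OC)c(OC)c1
F8 | step 5 | 1-(3-bromo-2,6-dimethoxyphenyl)-9-(3,4-dimethoxyphenyl)nonan-1-one | COc1ccc(Br)c(OC)c1C(=O)CCCCCCCCc1ccc(OC)c(OC)c1
F9 | step 1 | 5-bromo-1-(3,4-dimethoxyphenyl)pentan-1-one | COc1ccc(C(=O)CCCCBr)cc1OC
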